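## Retrosynthetic overview
1. The usual routes are avoided: chalcone / Algar–Flynn–Oyamada / methylation, and Allan–Robinson or Baker–Venkataraman. All of them start from an o-hydroxyacetophenone and close O1–C2.
2. Key disconnection O1–C8a: the pyranone is closed last by intramolecular Ullmann-type O-arylation of a 2-methoxy-1,3-diketone onto an ortho-bromoarene. The ring oxygen is the former B-ring ketone oxygen.
3. Second disconnection C3–C4: the enolate of 2-methoxy-1-(4-methoxyphenyl)ethanone is acylated with 2-bromo-3,4,5-trimethoxybenzoyl chloride, so the 3-OMe arrives preinstalled.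
4. The A ring comes from symmetric 3,4,5-trimethoxybenzoic acid, where either ortho C–H gives the 6,7,8-pattern. The B-ring ketone comes from a Weinreb ketone synthesis.
5. Ring order: rings A and B are bought, and ring C is the only ring formed, in the last step. There is no phenol, no protecting group and no late methylation.

Assumption: auranetin (3,6,7,8,4'-pentamethoxyflavone) is a flat, achiral molecule with no stereogenic element. The "single enantiomer" is therefore the compound itself and no asymmetric step is needed.

## Route

Step 1
Reactants: 1 3,4,5-trimethoxybenzoic acid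
Product: 2 2-bromo-3,4,5-trimethoxybenzoic acid
Conditions: Br2 (1.05 equiv), CHCl3, reflux, 6 h
Reagents that add atoms: bromine, BrBr
Why: Electrophilic aromatic bromination (SEAr) can give only one monobromide because the two free positions of the symmetric acid are equivalent and each is ortho/para-activated by OMe groups, while the first bromine and the carboxyl group slow a second bromination; no stereocentre is formed.

Step 2
Reactants: 2 2-bromo-3,4,5-trimethoxybenzoic acid
Product: 3 2-bromo-3,4,5-trimethoxybenzoyl chloride
Conditions: SOCl2 (3 equiv), toluene, 80 °C, 2 h; evaporate, use crude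
Reagents that add atoms: thionyl chloride, O=S(Cl)Cl
Why: Standard acyl chloride formation through the acyl chlorosulfite is driven by loss of gases, and the aryl bromide and aryl methyl ethers are inert to it.

Step 3
Reactants: 4 4-methoxyphenylmagnesium bromide; 5 N,2-dimethoxy-N-methylacetamide
Product: 7 2-methoxy-1-(4-methoxyphenyl)ethan-1-one, via magnesium hemiaminal chelate 6 (not isolated)
Conditions: THF, 0 °C to rt, 2 h; then 1 M HCl
Reagents that add atoms: none
Why: In this Weinreb ketone synthesis the five-membered magnesium chelate 6 (racemic centre, lost on collapse) survives until the acidic quench, so no second Grignard addition occurs.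

Step 4
Reactants: 7 2-methoxy-1-(4-methoxyphenyl)ethan-1-one; 3 2-bromo-3,4,5-trimethoxybenzoyl chloride
Product: 10 1-(2-bromo-3,4,5-trimethoxyphenyl)-2-methoxy-3-(4-methoxyphenyl)propane-1,3-dione, via lithium Z-enolate 8 (not isolated), via lithium diketonate 9 (not isolated)
Conditions: LiHMDS (2.2 equiv), THF, −78 °C, 45 min; add 3 (1.0 equiv), −78 °C to rt; then 1 M HCl
Reagents that add atoms: none
Why: This is a crossed Claisen-type C-acylation in which the OMe-chelated enolate 8 attacks the aroyl chloride and the second equivalent of base at once turns the product into the stabilised diketonate 9, which blocks over-acylation and is the sink into which any O-acyl enol ester is re-funnelled; the bromide has no ortho hydrogen, so no aryne can form, and the new C2 stereocentre is racemic, labile and erased in step 5.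

Step 5
Reactants: 10 1-(2-bromo-3,4,5-trimethoxyphenyl)-2-methoxy-3-(4-methoxyphenyl)propane-1,3-dione
Product: 12 auranetin (3,6,7,8-tetramethoxy-2-(4-methoxyphenyl)-4H-chromen-4-one), via potassium diketonate 11 (not isolated)
Conditions: CuI (10 mol %), 1,10-phenanthroline (20 mol %), K2CO3 (2 equiv), dry DMF, N2, 110 °C, 12 h
Reagents that add atoms: none
Why: In this intramolecular Ullmann-type O-arylation (helped by the SNAr activation of the ortho carbonyl, the oxygen counterpart of the Grohe quinolone closure) the diketonate 11 binds Cu(I) next to the C–Br bond, only the anisoyl-side enolate oxygen can reach that carbon through a six-membered ring, and loss of bromide gives the aromatic 4-pyranone while removing the only sp3 stereocentre.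

## Compound list
1 | 3,4,5-trimethoxybenzoic acid | COc1cc(C(=O)O)cc(OC)c1OC | starting material
2 | 2-bromo-3,4,5-trimethoxybenzoic acid | COc1cc(C(=O)O)c(Br)c(OC)c1OC | intermediate
3 | 2-bromo-3,4,5-trimethoxybenzoyl chloride | COc1cc(C(=O)Cl)c(Br)c(OC)c1OC | intermediate
4 | 4-methoxyphenylmagnesium bromide (THF solution) | COc1ccc([Mg]Br)cc1 | starting material
5 | N,2-dimethoxy-N-methylacetamide | COCC(=O)N(C)OC | starting material
6 | bromomagnesium salt of the tetrahedral Weinreb adduct (chelate, racemic, not isolated) | COCC(O[Mg]Br)(N(C)OC)c1ccc(OC)cc1 | intermediate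
7 | 2-methoxy-1-(4-methoxyphenyl)ethan-1-one | COCC(=O)c1ccc(OC)cc1 | intermediate
8 | lithium (Z)-2-methoxy-1-(4-methoxyphenyl)ethen-1-olate (not isolated) | [Li]O/C(=C\OC)c1ccc(OC)cc1 | intermediate
9 | lithium diketonate of 10, chelated U-form, (E)-enolate (not isolated) | [Li]O/C(c1ccc(OC)cc1)=C(/OC)C(=O)c1cc(OC)c(OC)c(OC)c1Br | intermediate
10 | 1-(2-bromo-3,4,5-trimethoxyphenyl)-2-methoxy-3-(4-methoxyphenyl)propane-1,3-dione (racemic, labile C2) | COc1ccc(C(=O)C(OC)C(=O)c2cc(OC)c(OC)c(OC)c2Br)cc1 | intermediate
11 | potassium diketonate of 10, (E)-enolate (not isolated) | [K]O/C(c1ccc(OC)cc1)=C(/OC)C(=O)c1cc(OC)c(OC)c(OC)c1Br | intermediate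
12 | auranetin, 3,6,7,8,4'-pentamethoxyflavone (achiral) | COc1ccc(-c2oc3c(OC)c(OC)c(OC)cc3c(=O)c2OC)cc1 | target

## Step count and risks
Total step count: 5. Longest linear sequence: 4 (steps 1, 2, 4, 5). Step 3 is the convergent branch.

**Step 5 is the most likely to fail.** The C–Br carbon is flanked by two ortho substituents on an electron-rich ring, and hot carbonate can cleave the diketone by retro-Claisen.
- The fallback sets out from 2 and comes back to the route at 12.
- It makes the aryl C–O bond early, on the simple acid, where the neighbouring carboxylate strongly accelerates copper catalysis. The ring is then closed at O1–C2 by dehydration.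
- Compound 2 with catalytic CuSO4, pyridine and aqueous Na2CO3 at 95 °C gives 2-hydroxy-3,4,5-trimethoxybenzoic acid F1.
- MeOH with catalytic H2SO4 at reflux gives methyl 2-hydroxy-3,4,5-trimethoxybenzoate F2.
- F2 is added to an excess of enolate 8 (from 7, LiHMDS 3.5 equiv in total, THF, −78 °C to rt). This gives 1-(2-hydroxy-3,4,5-trimethoxyphenyl)-2-methoxy-3-(4-methoxyphenyl)propane-1,3-dione F3.
- AcOH with catalytic H2SO4 at 100 °C cyclodehydrates F3 to 12.

**Step 4 is the second risk.** The α-substituted enolate and the hindered ortho-bromo aroyl chloride may give O-acylation or react sluggishly.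
- The fallback sets out from 3 and comes back to the route at 10.
- It replaces the acylation by an aldol addition followed by oxidation, which has no C/O ambiguity.
- Compound 3 is reduced with LiAlH(OtBu)3 (THF, −78 °C) to 2-bromo-3,4,5-trimethoxybenzaldehyde F4.
- Enolate 8 (from 7, LiHMDS, THF, −78 °C) adds to F4. This gives 3-(2-bromo-3,4,5-trimethoxyphenyl)-3-hydroxy-2-methoxy-1-(4-methoxyphenyl)propan-1-one F5, a racemic diastereomer mixture in which both centres are later erased.
- Dess–Martin periodinane in CH2Cl2 oxidises F5 to 10.

**Step 1 is the third risk.** Ipso attack para to the 4-OMe group can cause bromodecarboxylation, and dibromination is possible.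
- The fallback sets out from 1 and comes back to the route at 2.
- It replaces SEAr by carboxylate-directed ortho-metalation.
- Compound 1 with s-BuLi/TMEDA (2.2 equiv, THF, −78 °C) is lithiated at the position flanked by carboxylate and OMe. This gives lithium 2-lithio-3,4,5-trimethoxybenzoate F6.
- F6 is quenched with 1,2-dibromotetrachloroethane and acidified with HCl to give 2.

## Further compounds
F1 | step 5 | 2-hydroxy-3,4,5-trimethoxybenzoic acid | COc1cc(C(=O)O)c(O)c(OC)c1OC
F2 | step 5 | methyl 2-hydroxy-3,4,5-trimethoxybenzoate | COC(=O)c1cc(OC)c(OC)c(OC)c1O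
F3 | step 5 | 1-(2-hydroxy-3,4,5-trimethoxyphenyl)-2-methoxy-3-(4-methoxyphenyl)propane-1,3-dione | COc1ccc(C(=O)C(OC)C(=O)c2cc(OC)c(OC)c(OC)c2O)cc1
F4 | step 4 | 2-bromo-3,4,5-trimethoxybenzaldehyde | COc1cc(C=O)c(Br)c(OC)c1OC
F5 | step 4 | 3-(2-bromo-3,4,5-trimethoxyphenyl)-3-hydroxy-2-methoxy-1-(4-methoxyphenyl)propan-1-one (racemic diastereomer mixture) | COc1ccc(C(=O)C(OC)C(O)c2cc(OC)c(OC)c(OC)c2Br)cc1
F6 | step 1 | lithium 2-lithio-3,4,5-trimethoxybenzoate | [Li]c1c(C(=O)O[Li])cc(OC)c(OC)c1OC
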